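**Retrosynthetic overview**
1. The oxepane closes last (C3–OH displaces a C16 triflate); C15 comes from hydroboration of a C14 isopropenyl group, and the C11 butanoate from ketone reduction and acylation.
2. Ring D comes from a Diels–Alder reaction of a C1=C10–C11=C12 dienyl ether (made from a C10 ketone by triflation and Stille coupling) with but-3-en-2-one.
3. Key step: the (E)-oxonene of the 2,9-ether-bridged bicycle is made by ring expansion, a hydride-terminated Grob-type fragmentation of the C2–C7 bond of a 7-oxanorbornane-fused cyclohexyl mesylate.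
4. That tricycle comes from an intramolecular furan Diels–Alder reaction of an (S)-furyl carbinol tethered to an isopropenyl ketone; C3 is set by asymmetric vinylation of 2-acetylfuran.
5. Ring order: furan → oxanorbornene plus ring A → oxonane/tetrahydrofuran bicycle → ring D → oxepane.

Assumption: atom labels C1–C16 follow the asbestinin skeleton (C2–O–C9 ether bridge; ring D = C1, C10–C14; ring A = C2–C7 in the tricyclic intermediates), and the ligand enantiomer in step 1 is the one that gives the (S)-carbinol.

**Route**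

Step 1
Reactants: 1 2-acetylfuran; 2 vinylmagnesium bromide
Product: 3 (S)-2-(furan-2-yl)but-3-en-2-ol
Conditions: 2, ZnCl2, THF, 0 °C (gives divinylzinc); then 1, Ti(OiPr)4 (1.2 equiv), chiral trans-cyclohexane-1,2-bis(sulfonamide) diol ligand (10 mol%), toluene, rt
Reagents that add atoms: none
Why: Titanium/bis(sulfonamide)-catalysed enantioselective alkenylzinc 1,2-addition to an aryl methyl ketone delivers the vinyl group to one ketone face and sets the (S)-tertiary carbinol that becomes C3.

Step 2
Reactants: 3 (S)-2-(furan-2-yl)but-3-en-2-ol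
Product: 4 (S)-triethyl{[2-(furan-2-yl)but-3-en-2-yl]oxy}silane
Conditions: Et3SiOTf, 2,6-lutidine, CH2Cl2, −78 °C
Reagents that add atoms: triethylsilyl trifluoromethanesulfonate, CC[Si](CC)(CC)OS(=O)(=O)C(F)(F)F
Why: Silyl triflate silylation of the hindered tertiary alcohol protects the acid-labile furyl carbinol for the Lewis-acid step without touching the stereocentre.

Step 3
Reactants: 4 (S)-triethyl{[2-(furan-2-yl)but-3-en-2-yl]oxy}silane; 5 2-bromopropene
Product: 7 (S)-6-(furan-2-yl)-2-methyl-6-(triethylsilyloxy)hept-1-en-3-one, via B-alkyl-9-BBN adduct 6 (not isolated)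
Conditions: 9-BBN, THF, 0 °C to rt; then 5, CO (1 atm), Pd(PPh3)4 (5 mol%), K3PO4, THF/benzene, rt
Reagents that add atoms: carbon monoxide, [C-]#[O+]
Why: Anti-Markovnikov hydroboration of the vinyl group followed by carbonylative Suzuki–Miyaura coupling of the B-alkyl-9-BBN with the vinyl bromide gives the isopropenyl ketone in one operation and creates no stereocentre.

Step 4
Reactants: 7 (S)-6-(furan-2-yl)-2-methyl-6-(triethylsilyloxy)hept-1-en-3-one
Product: 8 tricyclic ketone (7-oxanorbornene with bridgeheads C2 and C9 and C1=C10; fused at C2–C7 to ring A cyclohexanone; C6 ketone; C7 methyl endo; 3S with C3 methyl equatorial and OSiEt3 axial)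
Conditions: MeAlCl2 (1.1 equiv), CH2Cl2, −78 °C
Reagents that add atoms: none
Why: Lewis-acid-promoted intramolecular Diels–Alder reaction of the furan with the tethered α-methyl enone closes ring A and the oxanorbornene through a chair-like exo transition state (C3 methyl pseudo-equatorial, silyloxy pseudo-axial and anti to the furan oxygen), so the C3 centre sets C2, C7 and C9.

Step 5
Reactants: 8 tricyclic ketone
Product: 9 C6 equatorial alcohol of 8 (6-OH cis to the C7 methyl)
Conditions: NaBH4, MeOH, 0 °C
Reagents that add atoms: none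
Why: Borohydride reduction by axial hydride attack on the rigid cyclohexanone, away from the axial angular methyl, gives the equatorial C6 alcohol whose C–O bond is antiperiplanar to C7–C2.

Step 6
Reactants: 9 C6 equatorial alcohol
Product: 10 C6 methanesulfonate of 9
Conditions: MsCl, Et3N, CH2Cl2, 0 °C
Reagents that add atoms: methanesulfonyl chloride, CS(=O)(=O)Cl
Why: O-Sulfonylation installs the nucleofuge with retention at C6.

Step 7
Reactants: 10 C6 methanesulfonate
Product: 12 C10 exo-alcohol of 10 (C1–C10 saturated; mesylate retained), via exo-alkylborane 11 (not isolated)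
Conditions: BH3·THF, THF, 0 °C; then 30% H2O2, aq. NaHCO3, 0 °C
Reagents that add atoms: hydrogen peroxide, OO
Why: Hydroboration–oxidation of the strained alkene occurs on the exo face with boron at C10 (distal to the substituted bridgehead C2), which removes the alkene before ionisation and installs the oxygen that becomes the C10 ketone.

Step 8
Reactants: 12 C10 exo-alcohol mesylate
Product: 14 (6E)-bicyclic ether alcohol (2,9-epoxycyclodec-6-ene; 3-methyl-3-OSiEt3; 7-methyl; 10-OH; C2, C3 and C9 as in the target), via bridged oxocarbenium mesylate 13 (not isolated)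
Conditions: Et3SiH (5 equiv), 2,6-lutidine, (CF3)2CHOH, 45 °C
Reagents that add atoms: none
Why: Proposed new method: a hydride-terminated Grob (Wharton-type) fragmentation in which the bridging ether oxygen of a 7-oxanorbornane is the electron donor — the equatorial C6 mesylate ionises antiperiplanar to the C7–C2 bond and an oxygen lone pair, C7–C2 cleaves with release of bicyclic strain to give the (E)-C6=C7 alkene stereospecifically (C8 equatorial and methyl axial on C7) and oxocarbenium 13, and Et3SiH reduces 13 on its only open face to give C2–H cis to C9–H; the closest known reactions are alkoxide-driven Wharton–Grob ring expansions of 1,3-diol monosulfonates, hydride-terminated aza-Grob fragmentations and silane reductions of cyclic oxocarbenium ions.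

Step 9
Reactants: 14 (6E)-bicyclic ether alcohol
Product: 15 C10 ketone of 14
Conditions: DMP, NaHCO3, CH2Cl2, rt
Reagents that add atoms: none
Why: Dess–Martin oxidation of the secondary alcohol is neutral and leaves the silyl ether, the trisubstituted alkene and the α-stereocentre C9 untouched.

Step 10
Reactants: 15 C10 ketone
Product: 17 C10 enol triflate (C1=C10) of 15, via potassium enolate 16 (not isolated)
Conditions: KN(SiMe3)2, THF, −78 °C; then PhNTf2
Reagents that add atoms: N-phenylbis(trifluoromethanesulfonimide), O=S(=O)(N(c1ccccc1)S(=O)(=O)C(F)(F)F)C(F)(F)F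
Why: Kinetic enolisation takes the accessible C1 proton in preference to the α-alkoxy C9 proton, and O-triflation gives the vinyl triflate without touching C2 or C9.

Step 11
Reactants: 18 ethyl (Z)-prop-1-enyl ether
Product: 20 (E)-tributyl(1-ethoxyprop-1-en-1-yl)stannane, via lithiated enol ether 19 (not isolated)
Conditions: t-BuLi, THF, −78 to 0 °C; then Bu3SnCl, −78 °C
Reagents that add atoms: tributyltin chloride, CCCC[Sn](Cl)(CCCC)CCCC
Why: α-Lithiation of the enol ether and stannylation proceed with retention of alkene geometry, so the methyl group stays cis to ethoxy.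

Step 12
Reactants: 17 C10 enol triflate; 20 (E)-tributyl(1-ethoxyprop-1-en-1-yl)stannane
Product: 21 dienyl ether (C1=C10 with a (Z)-1-ethoxyprop-1-enyl group on C10)
Conditions: Pd(PPh3)4 (5 mol%), CuI, LiCl, DMF, 50 °C
Reagents that add atoms: none
Why: Stille coupling of a vinyl triflate with an α-alkoxyvinylstannane forms the C10–C11 bond with retention of both alkene geometries.

Step 13
Reactants: 21 dienyl ether; 22 but-3-en-2-one
Product: 24 tricyclic methyl ketone (ring D cyclohexene with C10=C11 enol ether; 12-methyl; 14-acetyl equatorial; C1, C12 and C14 as in the target), via kinetic C14-epimeric adduct 23 (not isolated)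
Conditions: 22 (5 equiv), toluene, 60 °C; then DBU, rt
Reagents that add atoms: none
Why: In this Diels–Alder reaction the 2-alkoxydiene gives the para regiochemistry (acetyl on C14), the dienophile adds to the diene face anti to the oxonene bridge (setting C1), the outside methyl of the (Z)-enol ether ends cis to C2 (setting C12), and DBU then epimerises the endo acetyl at C14 to the equatorial natural configuration while C12 is protected as the enol ether.

Step 14
Reactants: 24 tricyclic methyl ketone
Product: 25 14-isopropenyl analogue of 24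
Conditions: Ph3PCH3Br, KOtBu, THF, 0 °C to rt
Reagents that add atoms: methyltriphenylphosphonium bromide, C[P+](c1ccccc1)(c1ccccc1)c1ccccc1.[Br-]
Why: Wittig methylenation converts the methyl ketone into the isopropenyl group without epimerising C14 and leaves the enol ether intact.

Step 15
Reactants: 25 14-isopropenyl enol ether
Product: 26 tricyclic C11 ketone (free C3–OH; 14-isopropenyl; C1, C2, C3, C9, C10, C12 and C14 as in the target)
Conditions: 1 M HCl, THF, 0 °C
Reagents that add atoms: water, O
Why: Mild acid hydrolysis of the enol ether protonates C10 on the convex face to give the cis-fused ketone, removes the silyl ether, and is short and cold enough to avoid epimerising the C12 methyl.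

Step 16
Reactants: 26 tricyclic C11 ketone
Product: 27 C11 alcohol of 26 (11R; OH cis to the C9–C10 bond and to the C12 methyl)
Conditions: NaBH4, MeOH, −20 °C
Reagents that add atoms: none
Why: Borohydride reduction from the convex face of the cis-fused ring D gives the equatorial C11 alcohol.

Step 17
Reactants: 27 C11 alcohol; 28 butanoyl chloride
Product: 29 C11 butanoate of 27
Conditions: pyridine, DMAP (cat.), CH2Cl2, 0 °C
Reagents that add atoms: none
Why: Acylation is selective for the secondary C11 alcohol over the tertiary C3 alcohol.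

Step 18
Reactants: 29 C11 butanoate
Product: 31 C16 primary alcohol (15R) of 29, via B-alkyl-9-BBN adduct 30 (not isolated)
Conditions: 9-BBN, THF, rt; then 30% H2O2, aq. NaHCO3, 0 °C
Reagents that add atoms: hydrogen peroxide, OO
Why: 9-BBN hydroborates the 1,1-disubstituted isopropenyl group in preference to the trisubstituted ring alkene and attacks the less hindered face of its A(1,3)-minimised rotamer, so hydroboration–oxidation sets C15 and frees the C16 alcohol.

Step 19
Reactants: 31 C16 primary alcohol
Product: 33 4-deoxyasbestinin A, via primary triflate 32 (not isolated)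
Conditions: Tf2O, 2,6-lutidine, CH2Cl2, −78 to 0 °C
Reagents that add atoms: none
Why: Selective triflation of the primary alcohol is followed by intramolecular Williamson-type displacement by the tertiary C3 hydroxyl, closing the oxepane with retention at C3.

**Compound list**
1 | 2-acetylfuran | CC(=O)c1ccco1 | starting material
2 | vinylmagnesium bromide | C=C[Mg]Br | starting material
3 | (S)-2-(furan-2-yl)but-3-en-2-ol | O[C@@](c1ccco1)(C)C=C | intermediate
4 | (S)-triethyl{[2-(furan-2-yl)but-3-en-2-yl]oxy}silane | CC[Si](CC)(CC)O[C@@](c1ccco1)(C)C=C | intermediate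
5 | 2-bromopropene | CC(Br)=C | starting material
6 | 9-[(3S)-3-(furan-2-yl)-3-(triethylsilyloxy)butyl]-9-borabicyclo[3.3.1]nonane | CC[Si](CC)(CC)O[C@@](c1ccco1)(C)CCB1C2CCCC1CCC2 | intermediate
7 | (S)-6-(furan-2-yl)-2-methyl-6-(triethylsilyloxy)hept-1-en-3-one | CC[Si](CC)(CC)O[C@@](c1ccco1)(C)CCC(=O)C(C)=C | intermediate
8 | tricyclic ketone (oxanorbornene fused to ring A; C6=O; C7 methyl endo; 3S) | CC[Si](CC)(CC)O[C@@]1(C)CCC(=O)[C@]2(C)C[C@@H]3O[C@]12C=C3 | intermediate
9 | C6 equatorial alcohol of 8 | CC[Si](CC)(CC)O[C@@]1(C)CC[C@@H](O)[C@]2(C)C[C@@H]3O[C@]12C=C3 | intermediate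
10 | C6 methanesulfonate of 9 | CC[Si](CC)(CC)O[C@@]1(C)CC[C@@H](OS(C)(=O)=O)[C@]2(C)C[C@@H]3O[C@]12C=C3 | intermediate
11 | C10 exo-borane of 10 | CC[Si](CC)(CC)O[C@@]1(C)CC[C@@H](OS(C)(=O)=O)[C@]2(C)C[C@@H]3O[C@]12C[C@H]3B | intermediate
12 | C10 exo-alcohol of 10 | CC[Si](CC)(CC)O[C@@]1(C)CC[C@@H](OS(C)(=O)=O)[C@]2(C)C[C@@H]3O[C@]12C[C@H]3O | intermediate
13 | bridged C2 oxocarbenium methanesulfonate with (6E)-alkene | CC[Si](CC)(CC)O[C@@]1(C)CC/C=C(\C)C[C@@H]2[O+]=C1C[C@H]2O.CS(=O)(=O)[O-] | intermediate
14 | (6E)-bicyclic ether alcohol (C10–OH) | CC[Si](CC)(CC)O[C@@]1(C)CC/C=C(\C)C[C@@H]2O[C@H]1C[C@H]2O | intermediate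
15 | C10 ketone of 14 | CC[Si](CC)(CC)O[C@@]1(C)CC/C=C(\C)C[C@@H]2O[C@H]1CC2=O | intermediate
16 | potassium enolate of 15 | CC[Si](CC)(CC)O[C@@]1(C)CC/C=C(\C)C[C@@H]2O[C@H]1C=C2[O-].[K+] | intermediate
17 | C10 enol triflate | CC[Si](CC)(CC)O[C@@]1(C)CC/C=C(\C)C[C@@H]2O[C@H]1C=C2OS(=O)(=O)C(F)(F)F | intermediate
18 | ethyl (Z)-prop-1-enyl ether | C/C=C\OCC | starting material
19 | 1-ethoxyprop-1-enyllithium | C/C=C(\OCC)[Li] | intermediate
20 | (E)-tributyl(1-ethoxyprop-1-en-1-yl)stannane | C/C=C(\OCC)[Sn](CCCC)(CCCC)CCCC | intermediate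
21 | dienyl ether (C10 bears (Z)-1-ethoxyprop-1-enyl) | CC[Si](CC)(CC)O[C@@]1(C)CC/C=C(\C)C[C@@H]2O[C@H]1C=C2/C(OCC)=C/C | intermediate
22 | but-3-en-2-one | CC(=O)C=C | starting material
23 | kinetic Diels–Alder adduct (C14 epimer of 24) | CCOC1=C2[C@H]([C@H](C[C@H]1C)C(C)=O)[C@@H]3O[C@H]2C/C(C)=C/CC[C@]3(C)O[Si](CC)(CC)CC | intermediate
24 | tricyclic methyl ketone (14-acetyl equatorial) | CCOC1=C2[C@H]([C@@H](C[C@H]1C)C(C)=O)[C@@H]3O[C@H]2C/C(C)=C/CC[C@]3(C)O[Si](CC)(CC)CC | intermediate
25 | 14-isopropenyl enol ether | CCOC1=C2[C@H]([C@@H](C[C@H]1C)C(C)=C)[C@@H]3O[C@H]2C/C(C)=C/CC[C@]3(C)O[Si](CC)(CC)CC | intermediate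
26 | tricyclic C11 ketone with free C3–OH | O=C1[C@@H]2[C@H]([C@@H](C[C@H]1C)C(C)=C)[C@@H]3O[C@H]2C/C(C)=C/CC[C@]3(C)O | intermediate
27 | C11 alcohol (11R) | O[C@H]1[C@@H]2[C@H]([C@@H](C[C@H]1C)C(C)=C)[C@@H]3O[C@H]2C/C(C)=C/CC[C@]3(C)O | intermediate
28 | butanoyl chloride | CCCC(=O)Cl | starting material
29 | C11 butanoate | CCCC(=O)O[C@H]1[C@@H]2[C@H]([C@@H](C[C@H]1C)C(C)=C)[C@@H]3O[C@H]2C/C(C)=C/CC[C@]3(C)O | intermediate
30 | B-alkyl-9-BBN adduct of 29 (boron on C16) | CCCC(=O)O[C@H]1[C@@H]2[C@H]([C@@H](C[C@H]1C)[C@@H](C)CB4C5CCCC4CCC5)[C@@H]3O[C@H]2C/C(C)=C/CC[C@]3(C)O | intermediate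
31 | C16 primary alcohol (15R) | CCCC(=O)O[C@H]1[C@@H]2[C@H]([C@@H](C[C@H]1C)[C@@H](C)CO)[C@@H]3O[C@H]2C/C(C)=C/CC[C@]3(C)O | intermediate
32 | C16 triflate of 31 | CCCC(=O)O[C@H]1[C@@H]2[C@H]([C@@H](C[C@H]1C)[C@@H](C)COS(=O)(=O)C(F)(F)F)[C@@H]3O[C@H]2C/C(C)=C/CC[C@]3(C)O | intermediate
33 | 4-deoxyasbestinin A | CCCC(=O)O[C@H]1[C@@H]2[C@@H]3[C@@H](C[C@H]1C)[C@@H](C)CO[C@@]1(C)CC/C=C(\C)C[C@@H]2O[C@@H]31 | target

**Step count and risks**

Total step count: 19. Longest linear sequence: 18 (steps 1–10 and 12–19; step 11 makes the stannane).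

Three steps most likely to fail:

Step 8 (the proposed new fragmentation). The mesylate may ionise without C7–C2 cleavage (elimination or Wagner–Meerwein shift), or the α-silyloxy oxocarbenium may rearrange before hydride capture. The fallback uses known chemistry, sets out from 9 and comes back at 15. Nickel-catalysed hydroalumination ring opening of the oxabicyclic alkene (iBu2AlH, Ni(cod)2, dppb) cleaves C9–O and gives the ring-opened diol (C2 tertiary OH, C6 secondary OH, C9=C10) F4. Selective mesylation of the secondary hydroxyl gives the C6 monomesylate F5. KOtBu in THF then triggers the classical alkoxide-driven Wharton–Grob fragmentation to the (6E,9Z)-cyclodecadienone (C2 ketone) F6. NaBH4 gives the C2 alcohol F7. Transannular oxymercuration (Hg(OCOCF3)2) with oxidative demercuration (NaBH4, O2) re-forms the C2–O–C9 bridge and places a hydroxyl on C10, giving 14 together with its C10 epimer F8. DMP oxidation of both gives 15.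

Step 3 (carbonylative coupling). Direct, non-carbonylative coupling or protodeboronation may compete. The fallback sets out from 4 and comes back at 7. Hydroboration of 4 with 9-BBN and oxidation (H2O2, NaOH) gives (S)-3-(furan-2-yl)-3-(triethylsilyloxy)butan-1-ol F1. DMP oxidation gives (S)-3-(furan-2-yl)-3-(triethylsilyloxy)butanal F2. Isopropenylmagnesium bromide adds to give (6S)-6-(furan-2-yl)-2-methyl-6-(triethylsilyloxy)hept-1-en-3-ol F3 as a mixture of carbinol epimers, and DMP oxidation of F3 gives 7.

Step 13 (Diels–Alder reaction and C14 equilibration). But-3-en-2-one may react sluggishly or polymerise, and the ketone may equilibrate incompletely. The fallback sets out from 21 and comes back at 24. Cycloaddition with acrolein (toluene, rt), which is more reactive and gives a more easily epimerised adduct, followed by DBU gives the equatorial C14 aldehyde analogue of 24, F9. MeMgBr at −78 °C gives the secondary alcohols F10 (C15 epimers), and DMP oxidation gives 24.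

Further compounds
F1 | step 3 | (S)-3-(furan-2-yl)-3-(triethylsilyloxy)butan-1-ol | CC[Si](CC)(CC)O[C@@](c1ccco1)(C)CCO
F2 | step 3 | (S)-3-(furan-2-yl)-3-(triethylsilyloxy)butanal | CC[Si](CC)(CC)O[C@@](c1ccco1)(C)CC=O
F3 | step 3 | (6S)-6-(furan-2-yl)-2-methyl-6-(triethylsilyloxy)hept-1-en-3-ol (carbinol epimers) | CC[Si](CC)(CC)O[C@@](c1ccco1)(C)CCC(O)C(C)=C
F4 | step 8 | ring-opened diol (C2 tertiary OH, C6 secondary OH, C9=C10) | CC[Si](CC)(CC)O[C@@]1(C)CC[C@@H](O)[C@]2(C)CC=CC[C@@]12O
F5 | step 8 | C6 monomesylate of F4 | CC[Si](CC)(CC)O[C@@]1(C)CC[C@@H](OS(C)(=O)=O)[C@]2(C)CC=CC[C@@]12O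
F6 | step 8 | (6E,9Z)-cyclodecadienone (C2 ketone) | CC[Si](CC)(CC)O[C@@]1(C)CC/C=C(\C)C/C=C\CC1=O
F7 | step 8 | C2 alcohol of F6 | CC[Si](CC)(CC)O[C@@]1(C)CC/C=C(\C)C/C=C\C[C@@H]1O
F8 | step 8 | C10 epimer of 14 | CC[Si](CC)(CC)O[C@@]1(C)CC/C=C(\C)C[C@@H]2O[C@H]1C[C@@H]2O
F9 | step 13 | C14 aldehyde analogue of 24 | CCOC1=C2[C@H]([C@@H](C[C@H]1C)C=O)[C@@H]3O[C@H]2C/C(C)=C/CC[C@]3(C)O[Si](CC)(CC)CC
F10 | step 13 | C15 secondary alcohols from F9 (C15 epimers) | CCOC1=C2[C@H]([C@@H](C[C@H]1C)C(C)O)[C@@H]3O[C@H]2C/C(C)=C/CC[C@]3(C)O[Si](CC)(CC)CC
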